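**Retrosynthetic overview**

1. The target is (2S)-2-(2,4-dihydroxyphenyl)-5-hydroxy-7-methoxy-8-prenylflavan. The last step only removes two silyl ethers (5-O and 4'-O).
2. Key disconnection: the C3–C4 and O1–C2 bonds of the pyran ring C (O1–C2–C3–C4–C4a–C8a) are cut in one operation, a chiral-acid-catalysed o-quinone methide/hydroxystyrene oxa-[4+2]. It is invited by two features: C4 is a benzylic CH2 flanked by oxygenated C5 and C8a and para to C7-OMe (phloroglucinol ring A, so the o-quinone methide forms easily), and ring B carries 2'-OH (hydrogen-bond handle for the catalyst) and 4'-O (activates the vinyl group).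
3. The o-quinone methide precursor comes from symmetric 2,6-dihydroxy-4-methoxybenzaldehyde: C-prenylation (future C8 side chain), silylation of the unflanked OH (future 5-OH), reduction.
4. The styrene comes from 2,4-dihydroxybenzaldehyde: 4-O-silylation, Wittig methylenation.
5. Ring order: rings A and B are bought. Ring C is the only ring closed (step 6), and C2 (S), the only stereocentre, is set in the same step from two achiral monocyclic fragments.

Key step: step 6

Remark: 2,6-dihydroxy-4-methoxybenzaldehyde (1) is taken as a purchasable building block (the 4-O-methyl ether of 2,4,6-trihydroxybenzaldehyde). The catalyst antipode in step 6 is written from a hydrogen-bonding model, and its sense of induction is to be confirmed.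

**Route**

Step 1
Reactants: 1 2,6-dihydroxy-4-methoxybenzaldehyde
Product: 2 2,6-dihydroxy-4-methoxy-3-(3-methylbut-2-en-1-yl)benzaldehyde
Conditions: prenyl bromide (1.1 equiv), 10% aq KOH, 0 °C → rt; cold acidification to pH 5
Reagents that add atoms: prenyl bromide (1-bromo-3-methylbut-2-ene), CC(C)=CCBr
Why: Direct C-prenylation of an acylphloroglucinol-type phenoxide in water (the hydrogen-bonded oxygen directs the soft allylic electrophile to carbon); C3 and C5 of 1 are equivalent, so only one mono-C-prenyl isomer can form.

Step 2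
Reactants: 2 2,6-dihydroxy-4-methoxy-3-(3-methylbut-2-en-1-yl)benzaldehyde
Product: 3 2-hydroxy-4-methoxy-3-(3-methylbut-2-en-1-yl)-6-(triisopropylsilyloxy)benzaldehyde
Conditions: TIPSCl (1.05 equiv), imidazole, DMF, 0 °C
Reagents that add atoms: triisopropylsilyl chloride, CC(C)[Si](Cl)(C(C)C)C(C)C
Why: Regioselective phenol silylation; the bulky silyl chloride should take the 6-OH (next to a ring H) over the 2-OH, which is wedged between the formyl and prenyl groups and stays chelated to C=O.

Step 3
Reactants: 3 2-hydroxy-4-methoxy-3-(3-methylbut-2-en-1-yl)-6-(triisopropylsilyloxy)benzaldehyde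
Product: 4 [2-hydroxy-4-methoxy-3-(3-methylbut-2-en-1-yl)-6-(triisopropylsilyloxy)phenyl]methanol
Conditions: NaBH4, THF/MeOH, −20 → 0 °C; pH 7 phosphate buffer; used crude, without silica chromatography
Reagents that add atoms: none
Why: Borohydride reduction of the aldehyde; the free 2-OH buffers the benzylic alkoxide, so O→O migration of the bulky TIPS group should not compete at low temperature, and the acid-sensitive salicyl alcohol is carried on directly.

Step 4
Reactants: 5 2,4-dihydroxybenzaldehyde
Product: 6 2-hydroxy-4-(triisopropylsilyloxy)benzaldehyde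
Conditions: TIPSCl (1.05 equiv), imidazole, CH2Cl2, 0 °C
Reagents that add atoms: triisopropylsilyl chloride, CC(C)[Si](Cl)(C(C)C)C(C)C
Why: Selective silylation of the more acidic, non-chelated 4-OH; the 2-OH is hydrogen-bonded to the aldehyde and is left free as the later catalyst handle.

Step 5
Reactants: 6 2-hydroxy-4-(triisopropylsilyloxy)benzaldehyde
Product: 7 2-ethenyl-5-(triisopropylsilyloxy)phenol
Conditions: Ph3PCH3Br (2.5 equiv), NaHMDS (2.4 equiv), THF, 0 °C → rt; aq NH4Cl; stored cold with BHT
Reagents that add atoms: methyltriphenylphosphonium bromide, C[P+](c1ccccc1)(c1ccccc1)c1ccccc1.[Br-]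
Why: Wittig methylenation of a salicylaldehyde; one equivalent of base is consumed by the phenol, and the alkoxide-free base leaves the aryl silyl ether intact.

Step 6
Reactants: 4 [2-hydroxy-4-methoxy-3-(3-methylbut-2-en-1-yl)-6-(triisopropylsilyloxy)phenyl]methanol; 7 2-ethenyl-5-(triisopropylsilyloxy)phenol (1.5 equiv)
Product: 9 (2S)-2-[2-hydroxy-4-(triisopropylsilyloxy)phenyl]-7-methoxy-8-(3-methylbut-2-en-1-yl)-5-(triisopropylsilyloxy)chromane, via o-quinone methide 8 (not isolated)
Conditions: (R)-TRIP (10 mol %), 4 Å MS, toluene, 0 °C; 4 added over 6 h to 7 and catalyst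
Reagents that add atoms: none
Why: Proposed new method: the chiral phosphoric acid should dehydrate 4, whose benzylic carbon (future C4) sits ortho to two oxygens and para to one, to o-quinone methide 8 and bind it through P–OH···O=C while its P=O accepts the 2-OH of styrene 7, so that the vinyl terminus adds to the exocyclic CH2 (C3–C4) and the A-ring oxygen collapses on the B-ring-stabilised benzylic carbon (O1–C2) in an asynchronous inverse-electron-demand oxa-Diels–Alder reaction. The closest known reaction type is the chiral Brønsted acid-catalysed [4+2] cycloaddition of in situ o-quinone methides from o-hydroxybenzhydrols with styrenes and o-hydroxystyrenes to 2,4-disubstituted chromans; not yet shown is a methide carbon without substituent, where C2 is the only stereocentre. The pyran ring closes by formal [4+2] cycloaddition (in a stepwise reading: vinylogous Michael addition, then 6-exo-trig oxa-Michael closure onto the B-ring quinone methide). C2 is set by the catalyst, whose doubly hydrogen-bonded assembly shields one face of the styrene α-carbon; (R)-TRIP is written for 2S from this model and the sense has to be confirmed, the antipodal acid giving the mirror image. The step needs O1 to be the oxygen next to the prenyl group, which the silyl ether on the other ortho oxygen secures, and C–C bonding at the styrene terminus, which the 2-OH/4-OSi donor pattern secures. Slow addition keeps 8 dilute against self-condensation, and the weak acid at 0 °C should leave the prenyl olefin and the benzylic ether of the product alone.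

Step 7
Reactants: 9 (2S)-2-[2-hydroxy-4-(triisopropylsilyloxy)phenyl]-7-methoxy-8-(3-methylbut-2-en-1-yl)-5-(triisopropylsilyloxy)chromane
Product: 10 (2S)-2-(2,4-dihydroxyphenyl)-7-methoxy-8-(3-methylbut-2-en-1-yl)chroman-5-ol (target)
Conditions: TBAF (2.4 equiv), AcOH (2.4 equiv), THF, 0 °C; pH 6 buffer work-up
Reagents that add atoms: none
Why: Fluoride cleavage of both aryl silyl ethers; the acetic acid buffer keeps the 2'- and 4'-phenoxides from opening the pyran ring through a quinone methide, so C2 should not be touched, and the prenyl group is inert.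

**Compound list**

1 | 2,6-dihydroxy-4-methoxybenzaldehyde | COc1cc(O)c(C=O)c(O)c1 | starting material
2 | 2,6-dihydroxy-4-methoxy-3-(3-methylbut-2-en-1-yl)benzaldehyde | COc1cc(O)c(C=O)c(O)c1CC=C(C)C | intermediate
3 | 2-hydroxy-4-methoxy-3-(3-methylbut-2-en-1-yl)-6-(triisopropylsilyloxy)benzaldehyde | COc1cc(O[Si](C(C)C)(C(C)C)C(C)C)c(C=O)c(O)c1CC=C(C)C | intermediate
4 | [2-hydroxy-4-methoxy-3-(3-methylbut-2-en-1-yl)-6-(triisopropylsilyloxy)phenyl]methanol | COc1cc(O[Si](C(C)C)(C(C)C)C(C)C)c(CO)c(O)c1CC=C(C)C | intermediate
5 | 2,4-dihydroxybenzaldehyde | O=Cc1ccc(O)cc1O | starting material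
6 | 2-hydroxy-4-(triisopropylsilyloxy)benzaldehyde | O=Cc1ccc(O[Si](C(C)C)(C(C)C)C(C)C)cc1O | intermediate
7 | 2-ethenyl-5-(triisopropylsilyloxy)phenol | C=Cc1ccc(O[Si](C(C)C)(C(C)C)C(C)C)cc1O | intermediate
8 | 3-methoxy-6-methylidene-2-(3-methylbut-2-en-1-yl)-5-(triisopropylsilyloxy)cyclohexa-2,4-dien-1-one (o-quinone methide) | COC1=C(CC=C(C)C)C(=O)C(=C)C(O[Si](C(C)C)(C(C)C)C(C)C)=C1 | intermediate (not isolated)
9 | (2S)-2-[2-hydroxy-4-(triisopropylsilyloxy)phenyl]-7-methoxy-8-(3-methylbut-2-en-1-yl)-5-(triisopropylsilyloxy)chromane | COc1cc(O[Si](C(C)C)(C(C)C)C(C)C)c2c(c1CC=C(C)C)O[C@H](c1ccc(O[Si](C(C)C)(C(C)C)C(C)C)cc1O)CC2 | intermediate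
10 | (2S)-2-(2,4-dihydroxyphenyl)-7-methoxy-8-(3-methylbut-2-en-1-yl)chroman-5-ol | COc1cc(O)c2c(c1CC=C(C)C)O[C@H](c1ccc(O)cc1O)CC2 | target

**Step count**

Total steps: 7. Longest linear sequence: 5 (steps 1, 2, 3, 6, 7).

**Steps most likely to fail**

Step 6 (proposed new method). The catalyst may discriminate poorly between the two faces of the styrene α-carbon because the methide carbon of the o-quinone methide carries no substituent, and self-condensation of the quinone methide may outrun the cycloaddition. The fallback sets out from 4 and 7 and gives up catalyst control. The two are combined in toluene with catalytic achiral diphenyl phosphate and excess styrene, which is the established acid-promoted o-quinone methide/styrene hetero-Diels–Alder route to flavans. This gives racemic 2-[2-hydroxy-4-(triisopropylsilyloxy)phenyl]-7-methoxy-8-(3-methylbut-2-en-1-yl)-5-(triisopropylsilyloxy)chromane F1. Preparative SFC on a polysaccharide chiral stationary phase then separates 9 from its (2R)-enantiomer F2, and the route is rejoined at 9.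

Step 1. O-alkylation and double C-alkylation may compete with mono-C-alkylation, and the allylic bromide may hydrolyse in the aqueous base. The fallback sets out from 1 and installs the prenyl group by sigmatropic rearrangement. One phenol is etherified with 3-chloro-3-methylbut-1-yne (DBU, cat. CuCl2, MeCN, 0 °C) to give 2-hydroxy-4-methoxy-6-[(2-methylbut-3-yn-2-yl)oxy]benzaldehyde F3. Lindlar semi-hydrogenation gives 2-hydroxy-4-methoxy-6-[(2-methylbut-3-en-2-yl)oxy]benzaldehyde F4. Heating in toluene or xylene effects the aromatic Claisen rearrangement to the only free ortho position, and the route is rejoined at 2.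

Step 2. The silyl chloride may not discriminate fully between the two chelated phenols, or bis-silylation may occur. The fallback sets out from 1 and moves the silylation ahead of the prenylation, so that symmetry fixes the regiochemistry. Compound 1 is mono-silylated (TIPSCl, imidazole) to 2-hydroxy-4-methoxy-6-(triisopropylsilyloxy)benzaldehyde F5. The remaining phenol is converted with 3-chloro-3-methylbut-1-yne (DBU, cat. CuCl2) into 4-methoxy-2-[(2-methylbut-3-yn-2-yl)oxy]-6-(triisopropylsilyloxy)benzaldehyde F6. Lindlar semi-hydrogenation gives 4-methoxy-2-[(2-methylbut-3-en-2-yl)oxy]-6-(triisopropylsilyloxy)benzaldehyde F7. Thermal Claisen rearrangement then places the prenyl group ortho to the liberated phenol, and the route is rejoined at 3.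

**Further compounds**

F1 | step 6 | racemic 2-[2-hydroxy-4-(triisopropylsilyloxy)phenyl]-7-methoxy-8-(3-methylbut-2-en-1-yl)-5-(triisopropylsilyloxy)chromane | COc1cc(O[Si](C(C)C)(C(C)C)C(C)C)c2c(c1CC=C(C)C)OC(c1ccc(O[Si](C(C)C)(C(C)C)C(C)C)cc1O)CC2
F2 | step 6 | (2R)-2-[2-hydroxy-4-(triisopropylsilyloxy)phenyl]-7-methoxy-8-(3-methylbut-2-en-1-yl)-5-(triisopropylsilyloxy)chromane | COc1cc(O[Si](C(C)C)(C(C)C)C(C)C)c2c(c1CC=C(C)C)O[C@@H](c1ccc(O[Si](C(C)C)(C(C)C)C(C)C)cc1O)CC2
F3 | step 1 | 2-hydroxy-4-methoxy-6-[(2-methylbut-3-yn-2-yl)oxy]benzaldehyde | COc1cc(O)c(C=O)c(OC(C)(C)C#C)c1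
F4 | step 1 | 2-hydroxy-4-methoxy-6-[(2-methylbut-3-en-2-yl)oxy]benzaldehyde | COc1cc(O)c(C=O)c(OC(C)(C)C=C)c1
F5 | step 2 | 2-hydroxy-4-methoxy-6-(triisopropylsilyloxy)benzaldehyde | COc1cc(O)c(C=O)c(O[Si](C(C)C)(C(C)C)C(C)C)c1
F6 | step 2 | 4-methoxy-2-[(2-methylbut-3-yn-2-yl)oxy]-6-(triisopropylsilyloxy)benzaldehyde | COc1cc(OC(C)(C)C#C)c(C=O)c(O[Si](C(C)C)(C(C)C)C(C)C)c1
F7 | step 2 | 4-methoxy-2-[(2-methylbut-3-en-2-yl)oxy]-6-(triisopropylsilyloxy)benzaldehyde | COc1cc(OC(C)(C)C=C)c(C=O)c(O[Si](C(C)C)(C(C)C)C(C)C)c1
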